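Locants used throughout: decalin carbons C1–C10 in drimane numbering, C11 for the linking methylene, C1′–C5′ for the five-membered ring (C1′ carbinol, C4′ ketone, C5′ the CH).

## The problem

Target 9 joins a trans-fused Δ3-octalin (ring A: C1–C5, C10; ring B: C5–C10) to a ring-contracted, fully oxygenated cyclopentenone through the single methylene C11. The decalin carries four contiguous stereocentres: quaternary C5 (β-methyl), C10 (α-H), C9 (β-methyl, axial and 1,3-diaxial to the C5 methyl) and quaternary C8 (α-methyl, β-C11). Because C11 sits on C8 and not on C9, C8 is a neopentyl junction that no late alkylation will form, and the axial C9 methyl cannot be reached by equilibration. These four centres can control one another through the ring fusion, but the freely rotating C11 methylene insulates them from C1′ and C5′. C5′ is α to the C4′ ketone and epimerisable, so it can only follow C1′ thermodynamically, and C1′ has no neighbour able to direct it. The cyclopentenone combines an enol ether, a tertiary α-hydroxy ester and a β-hydroxy ketone, and the C3=C4 alkene beside quaternary C5 is prone to protonation and methyl shift in acid, so the five-membered ring should appear last and under mild conditions. The first enabling feature is that C4(Me)=C3, C5(Me), C10(H), C9(H)(Me) and C8(Me)(C11) are the atoms of a drimane in which C11, the C10 methyl, the C5 hydrogen and one C4 methyl have each moved to the adjacent carbon, so all fifteen carbons map onto a farnesyl chain and all four stereocentres onto one folding event. The second is that C1′(OH)(CO2Me) flanked by C5′H–C4′(=O)–C3′(OMe)=C2′H is what a benzilic shift of a 2-hydroxy-5-methoxy-3-alkyl-1,4-benzoquinone produces, so the five-membered ring can pass through the cationic chemistry as a benzene ring.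

## Retrosynthesis

**9 to 8.** In the reverse sense the C1′–C5′ bond is opened, C5′ is joined to the ester carbon and methanol is removed, which returns the six-membered hydroxy methoxy quinone 8. The neighbouring cuts (C11–C5′, or C11–C8 with a preformed cyclopentenone) would need a substitution at a neopentyl carbon or a bond to a quaternary centre. Here both five-ring stereocentres disappear and the oxygen pattern becomes that of a flat quinone. The forward step asks methoxide to add to the keto tautomer of 8 and the ring carbon bearing C11 to shift. It offers no facial control at C1′, so the target must be taken from an equilibrating mixture of C1′/C5′ isomers.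

**8 to 7 to 6.** These are changes at oxygen only: hydrolysis of one vinylogous ester in dimethoxyquinone 7, and oxidative demethylation of tetramethoxyarene 6. Carrying a 1,2,4,5-tetraoxygenated benzene from the start is preferred over oxygenating a simple quinone late, because additions of an alcohol and of oxygen to an alkylquinone give regioisomers. In 6 the positions of the future hydroxyl and methoxyl are fixed by the substitution pattern. The forward steps need an oxidant that leaves the C3=C4 alkene alone and a hydrolysis that selects the methoxyl flanked by the alkyl branch.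

**6 to 5 (key disconnection).** The C4–C5 and C9–C10 bonds are cut, and C11 is returned to C9, a methyl to C10, a hydrogen to C5 and a methyl to C4. This opens rings A and B, removes all four decalin stereocentres and leaves the achiral farnesyl arene 5. The competing cuts build ring B by cycloaddition or assemble the decalin from a bicyclic diketone; they use known chemistry but cost about ten steps for the same four centres. The forward reaction asks a proton-initiated class 2 terpene cyclase to fold 5 chair–chair, close both rings and let the C8 cation relax by four 1,2-shifts. The first of these must be the C11 benzyl group and not the aligned axial C9 hydrogen. The aryl group of 5 is chosen to help: it has no free hydroxyl and no free ortho position, so the two usual terminations (chroman ether formation and Friedel–Crafts closure) are blocked, and it is bulky and electron-rich at the migrating benzylic carbon.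

**5 to 4 and 2; 4 to 3; 2 to 1.** The C11–aryl bond is cut to aryllithium 4 and farnesyl bromide 2. Compound 4 comes from commercial 1,2,4,5-tetramethoxybenzene 3 by lithiation between two methoxy groups, and 2 from commercial (2E,6E)-farnesol 1. An acid-mediated Friedel–Crafts farnesylation would be one step shorter, but it exposes the triene to the conditions that cyclise and isomerise it. The organometallic coupling only has to keep the 2E geometry and attack the primary allylic carbon.

## Roads not taken

**Alternative 1: five-membered ring from the chiral pool.** The cut places the carbinol cyclopentane in quinic acid 1,5-lactone A1. Glycol cleavage of the cis-diol of A1 and an intramolecular aldol of the freed acetaldehyde arm onto the second aldehyde would give the bicyclic lactone aldehyde A2, with the C1′ carbinol carbon, its carboxyl carbon and the future C11 carbon in place.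
- Merit: C1′ is configured absolutely, because its configuration is carried over from A1. This is better than the chosen plan, which cannot control C1′ and has to rely on equilibration, separation and recycling.
- Weak points: A2 is a dehydration-prone β-hydroxy aldehyde whose oxygen pattern is far from the methoxy enone. The C11 aldehyde would have to be joined to the fully substituted C8, which needs a tertiary nucleophile on a preformed decalin. The decalin and its four centres remain unsolved.
- Comparison: the C1′ advantage is outweighed by a long, non-convergent sequence with the hardest bond (C8–C11) still open. The chosen plan offers six steps and the decalin and arene in one intermediate.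

**Alternative 2: Diels–Alder construction of ring B.** The silyloxy vinylcyclohexene A3 and citraconic anhydride A4 would combine endo to the tricyclic anhydride A5, forming C7–C8 and C9–C10 and placing the future C11 carbonyl and the future C9 methyl carbonyl cis on ring B.
- Merit: every step is known chemistry, and the C8 quaternary centre and its cis relation to the C9 substituent come from the geometry of the dienophile A4. In certainty this road is better than the chosen one.
- Weak points: C5 is left as an alkene carbon in A5, so the angular methyl and the trans ring fusion must be added afterwards. The two anhydride carbonyls must be told apart, one reduced to methyl and the other linked to the ring. The C3=C4 methyl alkene must be built from the silyl ether. Facial control in the cycloaddition of A3 with A4 rests on one remote stereocentre. The count passes fifteen steps before the five-membered ring is addressed.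
- Comparison: the chosen plan sets brevity (three steps to the complete decalin arene) against this certainty. A ring-by-ring decalin construction of the same conservative kind is kept as the fallback for the key step.

**Alternative 3: photochemical Wolff contraction.** The ortho-quinone diazide A6 would lose nitrogen on irradiation in the ester-forming alcohol, the ring carbon would shift to the carbene carbon, and the ketene would be trapped to give the cyclopentenone ester A7, which lacks the C1′ hydroxyl.
- Merit: the contraction is irreversible and regiodefined. A later enolate hydroxylation could enter anti to the C5′ substituent, which is the relative configuration of the target, so this road may control C1′ relative to C5′ better than the benzilic shift.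
- Weak points: A7 has a doubly activated C1′–H and isomerises and epimerises easily. Preparing A6 requires regioselective introduction of nitrogen next to a phenolic oxygen on an electron-rich ring in the presence of the alkene. An extra oxidation is needed. The decalin is still assumed.
- Comparison: this is an alternative end-game only and is longer. The chosen plan reaches the C1′ oxidation level in a redox-neutral step and answers the stereochemical question by equilibration and recycling.

Key step: step 3

Assumption: C1′ and C5′ of 9 are taken to equilibrate under methoxide (enolisation at C5′, retro-aldol/aldol across C1′–C5′), so step 6 is planned as equilibration, separation and recycling and not as a selective reaction.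

## Route

Step 1
Reactants: 1 (2E,6E)-farnesol
Product: 2 (2E,6E)-farnesyl bromide
Conditions: PBr3 (0.4 equiv), Et2O, −10 to 0 °C; used crude
Reagents that add atoms: phosphorus tribromide, BrP(Br)Br
Why: Bromination of a primary allylic alcohol through its phosphite ester by SN2 displacement; at low temperature allylic transposition and E/Z scrambling should stay minor.

Step 2
Reactants: 3 1,2,4,5-tetramethoxybenzene; 2 (2E,6E)-farnesyl bromide
Product: 5 3-[(2E,6E)-3,7,11-trimethyldodeca-2,6,10-trien-1-yl]-1,2,4,5-tetramethoxybenzene, via (2,3,5,6-tetramethoxyphenyl)lithium 4 (not isolated)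
Conditions: n-BuLi, TMEDA, THF, 0 °C; then CuBr·SMe2 (10 mol %), 2, −40 °C to rt
Reagents that add atoms: none
Why: Directed ortho-lithiation between two methoxy groups, then copper-mediated SN2 allylation at the primary carbon of the γ,γ-disubstituted allylic bromide, which should keep the 2E geometry and avoid the branched isomer.

Step 3
Reactants: 5 3-[(2E,6E)-3,7,11-trimethyldodeca-2,6,10-trien-1-yl]-1,2,4,5-tetramethoxybenzene
Product: 6 3-{[(1R,2R,4aS,8aS)-1,2,4a,5-tetramethyl-1,2,3,4,4a,7,8,8a-octahydronaphthalen-2-yl]methyl}-1,2,4,5-tetramethoxybenzene
Conditions: engineered squalene-hopene cyclase variant (class 2 terpene cyclase from Alicyclobacillus acidocaldarius, obtained by directed evolution), E. coli whole cells or membrane fraction, citrate buffer pH 6, 2-hydroxypropyl-β-cyclodextrin, 30–45 °C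
Reagents that add atoms: none
Why: Proposed new method: the active-site acid should protonate C3 of the terminal alkene of 5 held in a chair–chair fold, so that C5 attacks C4 and C9 attacks C10 in two 6-endo-trig cation–olefin closures (ring A, then ring B), each an anti addition across an E alkene, giving the drimanyl C8 cation with 10β-methyl, 5α-H, 9α-H and 9β-C11. The cation is then to relax by four suprafacial 1,2-shifts (C11 from C9 to C8 on the β face, methyl from C10 to C9 on the β face, hydride from C5 to C10 on the α face, methyl from C4 to C5 on the β face) and loss of a C3 proton to a base placed there, a net isomerisation. C8 (R, C11 β), C9 (R, methyl β with the original α-H kept), C10 (S, α-H) and C5 (S, β-methyl) all follow from the chair–chair fold and the suprafacial shifts, and the absolute sense follows from the face of protonation fixed by the enzyme, which in this enzyme family gives the normal drimane series. The closest known reactions are squalene-hopene cyclase bicyclisations of farnesyl and homofarnesyl substrates to drimane-type bicycles and the hydride–methyl–hydride–methyl cascade of clerodane-forming class 2 diterpene cyclases. What is new is that the first shift must be the benzylic C11 and not the axial C9 hydrogen, and that it passes through a secondary C9 cation. The step needs C11 to migrate in preference to H9, and needs no deprotonation at C7 or C12 and no water capture before C3. The substrate contributes by having no phenolic hydroxyl and no free ortho C–H (no chroman or Friedel–Crafts termination), a di-ortho-substituted benzyl group whose A(1,2) strain with the C8 methyl should favour the ring B twist that aligns C9–C11 with the empty orbital, and an electron-rich benzylic carbon of high migratory aptitude whose arene and ortho-methoxy oxygen can stabilise the C9 cation through space. The pocket must supply the remaining conformational control.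

Step 4
Reactants: 6 3-{[(1R,2R,4aS,8aS)-1,2,4a,5-tetramethyl-1,2,3,4,4a,7,8,8a-octahydronaphthalen-2-yl]methyl}-1,2,4,5-tetramethoxybenzene
Product: 7 2,5-dimethoxy-3-{[(1R,2R,4aS,8aS)-1,2,4a,5-tetramethyl-1,2,3,4,4a,7,8,8a-octahydronaphthalen-2-yl]methyl}cyclohexa-2,5-diene-1,4-dione
Conditions: (NH4)2Ce(NO3)6 (2.5 equiv), MeCN/H2O 2:1, 0 °C
Reagents that add atoms: water, O
Why: Oxidative demethylation of a para-dimethoxyarene by tetravalent cerium through the arene radical cation, with water adding at the ipso carbons and methanol leaving; the 1,2,4,5-pattern should give the 2,5-dimethoxy-para-quinone, and the isolated trisubstituted alkene is not expected to react.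

Step 5
Reactants: 7 2,5-dimethoxy-3-{[(1R,2R,4aS,8aS)-1,2,4a,5-tetramethyl-1,2,3,4,4a,7,8,8a-octahydronaphthalen-2-yl]methyl}cyclohexa-2,5-diene-1,4-dione
Product: 8 2-hydroxy-5-methoxy-3-{[(1R,2R,4aS,8aS)-1,2,4a,5-tetramethyl-1,2,3,4,4a,7,8,8a-octahydronaphthalen-2-yl]methyl}cyclohexa-2,5-diene-1,4-dione
Conditions: KOH (2 M aq.), MeOH, 0 °C to rt; then 1 M HCl
Reagents that add atoms: potassium hydroxide, [K+].[OH-]
Why: Addition–elimination of hydroxide at a vinylogous ester carbon; the methoxyl wedged between the alkyl branch and a carbonyl is twisted out of conjugation, so its carbon should be the more electrophilic, and the resulting hydroxyquinone anion resists a second hydrolysis.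

Step 6
Reactants: 8 2-hydroxy-5-methoxy-3-{[(1R,2R,4aS,8aS)-1,2,4a,5-tetramethyl-1,2,3,4,4a,7,8,8a-octahydronaphthalen-2-yl]methyl}cyclohexa-2,5-diene-1,4-dione
Product: 9 methyl (1R,5S)-1-hydroxy-3-methoxy-4-oxo-5-{[(1R,2R,4aS,8aS)-1,2,4a,5-tetramethyl-1,2,3,4,4a,7,8,8a-octahydronaphthalen-2-yl]methyl}cyclopent-2-ene-1-carboxylate (dysidenone B)
Conditions: NaOMe (5 equiv), degassed MeOH, Ar, 0 to 50 °C; AcOH quench; preparative HPLC, other diastereomers resubmitted
Reagents that add atoms: sodium methoxide, C[O-].[Na+]
Why: Benzilic ester rearrangement with ring contraction: in the keto tautomer of the hydroxyquinone (quinone C3 protonated) methoxide adds to the C2 carbonyl, and C3 shifts from C2 to C1, so C1 becomes C1′ (alkoxide), C2 the ester carbon and C3 becomes C5′; methoxide exchange at the remaining vinylogous ester is degenerate. C1′ forms without facial bias and C5′ is epimerisable, so the (1′R,5′S) isomer is to be taken from the base-equilibrated mixture and the rest recycled.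

## Compound list

1 | (2E,6E)-farnesol | CC(C)=CCC/C(C)=C/CC/C(C)=C/CO | starting material
2 | (2E,6E)-farnesyl bromide | CC(C)=CCC/C(C)=C/CC/C(C)=C/CBr | intermediate
3 | 1,2,4,5-tetramethoxybenzene | COc1cc(OC)c(OC)cc1OC | starting material
4 | (2,3,5,6-tetramethoxyphenyl)lithium | [Li]c1c(OC)c(OC)cc(OC)c1OC | intermediate
5 | 3-[(2E,6E)-3,7,11-trimethyldodeca-2,6,10-trien-1-yl]-1,2,4,5-tetramethoxybenzene | CC(C)=CCC/C(C)=C/CC/C(C)=C/Cc1c(OC)c(OC)cc(OC)c1OC | intermediate
6 | 3-{[(1R,2R,4aS,8aS)-1,2,4a,5-tetramethyl-1,2,3,4,4a,7,8,8a-octahydronaphthalen-2-yl]methyl}-1,2,4,5-tetramethoxybenzene | COc1cc(OC)c(OC)c(C[C@@]2(C)CC[C@]3(C)C(C)=CCC[C@H]3[C@H]2C)c1OC | intermediate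
7 | 2,5-dimethoxy-3-{[(1R,2R,4aS,8aS)-1,2,4a,5-tetramethyl-1,2,3,4,4a,7,8,8a-octahydronaphthalen-2-yl]methyl}cyclohexa-2,5-diene-1,4-dione | COC1=CC(=O)C(OC)=C(C[C@@]2(C)CC[C@]3(C)C(C)=CCC[C@H]3[C@H]2C)C1=O | intermediate
8 | 2-hydroxy-5-methoxy-3-{[(1R,2R,4aS,8aS)-1,2,4a,5-tetramethyl-1,2,3,4,4a,7,8,8a-octahydronaphthalen-2-yl]methyl}cyclohexa-2,5-diene-1,4-dione | COC1=CC(=O)C(O)=C(C[C@@]2(C)CC[C@]3(C)C(C)=CCC[C@H]3[C@H]2C)C1=O | intermediate
9 | methyl (1R,5S)-1-hydroxy-3-methoxy-4-oxo-5-{[(1R,2R,4aS,8aS)-1,2,4a,5-tetramethyl-1,2,3,4,4a,7,8,8a-octahydronaphthalen-2-yl]methyl}cyclopent-2-ene-1-carboxylate (dysidenone B) | COC(=O)[C@@]1(O)C=C(OC)C(=O)[C@H]1C[C@@]1(C)CC[C@]2(C)C(C)=CCC[C@H]2[C@H]1C | target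

Total step count: 6. Longest linear sequence: 6 steps (1 to 2 to 5 to 6 to 7 to 8 to 9).

## Least certain steps

**Step 3 (key step, proposed new method).**
- What may go wrong: the cascade may end early. Most likely is migration of the stereoelectronically aligned axial C9 hydrogen, which leads into the avarane-type constitutional series. Also possible are proton loss from C7 or C12 right after bicyclisation, or hydration of the C8 cation. The benzyl shift is uphill because it creates a secondary C9 cation, and a cyclase variant that enforces it has to be found by evolution.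
- Fallback (known chemistry only, sets out from 3, returns at 6): the cascade is abandoned and the decalin is built ring by ring. Commercial (S)-8a-methyl-3,4,8,8a-tetrahydronaphthalene-1,6(2H,7H)-dione F1 is converted at its enone carbonyl into the 1,3-dithiolane F2 (ethane-1,2-dithiol, BF3·OEt2, MeOH), and Raney Ni desulfurises this to (S)-8a-methyl-3,4,6,7,8,8a-hexahydronaphthalen-1(2H)-one F3. MeMgBr/CeCl3 gives the tertiary carbinol (8aS)-1,8a-dimethyl-1,2,3,4,6,7,8,8a-octahydronaphthalen-1-ol F4, whose carbinol epimers are inconsequential. Hydroboration–oxidation (BH3·THF; NaOH, H2O2) from the face opposite the angular methyl gives the trans-fused diol (1R,4aS,8aR)-4a,5-dimethyldecahydronaphthalene-1,5-diol F5. Periodinane oxidation (DMP) gives (4aS,8aR)-5-hydroxy-4a,5-dimethyloctahydronaphthalen-1(2H)-one F6. Dehydration (SOCl2, pyridine; then RhCl3·3H2O in hot EtOH to move any exocyclic alkene into the ring) gives (4aS,8aR)-4a,5-dimethyl-3,4,4a,7,8,8a-hexahydronaphthalen-1(2H)-one F7, which carries C5, C10 and the C3=C4 methyl alkene. Aryllithium 4, made from 3 as in step 2, and DMF give 2,3,5,6-tetramethoxybenzaldehyde F8. Aldol condensation of F7 with F8 (KOH, EtOH) at C8, the only enolisable methylene, gives (2E,4aS,8aR)-4a,5-dimethyl-2-[(2,3,5,6-tetramethoxyphenyl)methylidene]-3,4,4a,7,8,8a-hexahydronaphthalen-1(2H)-one F9. Li/NH3 reduction forms the C8 enolate regiospecifically and MeI alkylates it axially from the α face, giving (2R,4aS,8aR)-2,4a,5-trimethyl-2-[(2,3,5,6-tetramethoxyphenyl)methyl]-3,4,4a,7,8,8a-hexahydronaphthalen-1(2H)-one F10 with C11 β and methyl α on C8. Methylenation of the hindered ketone (Ph3P=CH2, toluene, 90 °C) gives 1,2,4,5-tetramethoxy-3-{[(2R,4aS,8aS)-2,4a,5-trimethyl-1-methylidene-1,2,3,4,4a,7,8,8a-octahydronaphthalen-2-yl]methyl}benzene F11. Hydrogenation of the exocyclic alkene (H2, Pd/C, EtOAc, one equivalent) from the equatorial α side, away from the axial C5 methyl, should place the C9 methyl β and give 6. This replaces steps 1–3 by eleven operations, and C8 and C9 are then set by substrate control that would need to be verified.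

**Step 6.**
- What may go wrong: the shift creates C1′ with no facial selectivity, so a diastereomer mixture results. The hydroxyquinone anion may resist methoxide addition, and traces of oxygen would divert it to Hooker-type oxidative degradation.
- Fallback (sets out from 8, returns at 9): the contraction is run as the classical hydroxide-driven benzilic acid rearrangement (KOH, degassed aqueous dioxane), which is made irreversible by carboxylate formation. It gives (1R,5S)-1-hydroxy-3-methoxy-4-oxo-5-{[(1R,2R,4aS,8aS)-1,2,4a,5-tetramethyl-1,2,3,4,4a,7,8,8a-octahydronaphthalen-2-yl]methyl}cyclopent-2-ene-1-carboxylic acid F12 together with its diastereomers. The acid stage allows separation by crystallisation of amine salts, and the acid is then esterified with TMSCHN2 in MeOH/toluene to 9.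

**Step 5.**
- What may go wrong: hydroxide may attack the wrong methoxy-bearing carbon, or both, because the selectivity rests on a modest difference in conjugation.
- Fallback (sets out from 7, returns at 8): exhaustive hydrolysis (NaOH, aqueous dioxane, 60 °C) gives 2,5-dihydroxy-3-{[(1R,2R,4aS,8aS)-1,2,4a,5-tetramethyl-1,2,3,4,4a,7,8,8a-octahydronaphthalen-2-yl]methyl}cyclohexa-2,5-diene-1,4-dione F13. Acid-catalysed mono-etherification (MeOH, catalytic BF3·OEt2, rt) then takes place at the unhindered hydroxyl remote from the alkyl branch and gives 8.

**Step 2.**
- What may go wrong: SN2′ attack leading to branched coupling, lithium–halogen exchange with homocoupling, or partial loss of the 2E geometry; material altered in any of these ways would not be accepted by the enzyme.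
- Fallback (sets out from 4, returns at 5): transmetalation with ZnCl2 gives (2,3,5,6-tetramethoxyphenyl)zinc chloride F14. This is coupled with 2 under Pd(PPh3)4 (zerovalent palladium) in THF in a Negishi-type allyl–aryl coupling, which proceeds through a π-allyl complex and gives the linear product with retention of alkene geometry.

## Further compounds

F1 | step 3 | (S)-8a-methyl-3,4,8,8a-tetrahydronaphthalene-1,6(2H,7H)-dione | O=C1CC[C@]2(C)C(=O)CCCC2=C1
F2 | step 3 | 1,3-dithiolane of the enone carbonyl of F1 [(S)-6,6-(ethane-1,2-diyldisulfanediyl)-8a-methyl-3,4,6,7,8,8a-hexahydronaphthalen-1(2H)-one] | C12(SCCS1)CC[C@]3(C)C(=O)CCCC3=C2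
F3 | step 3 | (S)-8a-methyl-3,4,6,7,8,8a-hexahydronaphthalen-1(2H)-one | C1CC[C@]2(C)C(=O)CCCC2=C1
F4 | step 3 | (8aS)-1,8a-dimethyl-1,2,3,4,6,7,8,8a-octahydronaphthalen-1-ol (carbinol epimers) | C1CC[C@]2(C)C(C)(O)CCCC2=C1
F5 | step 3 | (1R,4aS,8aR)-4a,5-dimethyldecahydronaphthalene-1,5-diol (C5 carbinol epimers) | C1CC[C@]2(C)C(C)(O)CCC[C@H]2[C@@H]1O
F6 | step 3 | (4aS,8aR)-5-hydroxy-4a,5-dimethyloctahydronaphthalen-1(2H)-one | C1CC[C@]2(C)C(C)(O)CCC[C@H]2C1=O
F7 | step 3 | (4aS,8aR)-4a,5-dimethyl-3,4,4a,7,8,8a-hexahydronaphthalen-1(2H)-one | C1CC[C@]2(C)C(C)=CCC[C@H]2C1=O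
F8 | step 3 | 2,3,5,6-tetramethoxybenzaldehyde | O=Cc1c(OC)c(OC)cc(OC)c1OC
F9 | step 3 | (2E,4aS,8aR)-4a,5-dimethyl-2-[(2,3,5,6-tetramethoxyphenyl)methylidene]-3,4,4a,7,8,8a-hexahydronaphthalen-1(2H)-one | COc1cc(OC)c(OC)c(/C=C2\CC[C@]3(C)C(C)=CCC[C@H]3C2=O)c1OC
F10 | step 3 | (2R,4aS,8aR)-2,4a,5-trimethyl-2-[(2,3,5,6-tetramethoxyphenyl)methyl]-3,4,4a,7,8,8a-hexahydronaphthalen-1(2H)-one | COc1cc(OC)c(OC)c(C[C@@]2(C)CC[C@]3(C)C(C)=CCC[C@H]3C2=O)c1OC
F11 | step 3 | 1,2,4,5-tetramethoxy-3-{[(2R,4aS,8aS)-2,4a,5-trimethyl-1-methylidene-1,2,3,4,4a,7,8,8a-octahydronaphthalen-2-yl]methyl}benzene | COc1cc(OC)c(OC)c(C[C@@]2(C)CC[C@]3(C)C(C)=CCC[C@H]3C2=C)c1OC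
F12 | step 6 | (1R,5S)-1-hydroxy-3-methoxy-4-oxo-5-{[(1R,2R,4aS,8aS)-1,2,4a,5-tetramethyl-1,2,3,4,4a,7,8,8a-octahydronaphthalen-2-yl]methyl}cyclopent-2-ene-1-carboxylic acid | OC(=O)[C@@]1(O)C=C(OC)C(=O)[C@H]1C[C@@]1(C)CC[C@]2(C)C(C)=CCC[C@H]2[C@H]1C
F13 | step 5 | 2,5-dihydroxy-3-{[(1R,2R,4aS,8aS)-1,2,4a,5-tetramethyl-1,2,3,4,4a,7,8,8a-octahydronaphthalen-2-yl]methyl}cyclohexa-2,5-diene-1,4-dione | OC1=CC(=O)C(O)=C(C[C@@]2(C)CC[C@]3(C)C(C)=CCC[C@H]3[C@H]2C)C1=O
F14 | step 2 | (2,3,5,6-tetramethoxyphenyl)zinc chloride | COc1cc(OC)c(OC)c([Zn]Cl)c1OC
A1 | alternative 1 | quinic acid 1,5-lactone | O=C1O[C@@H]2C[C@@]1(O)C[C@@H](O)[C@H]2O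
A2 | alternative 1 | 4,6-dihydroxy-3-oxo-2-oxabicyclo[2.2.1]heptane-5-carbaldehyde | O=C[C@H]1[C@@H](O)[C@H]2C[C@]1(O)C(=O)O2
A3 | alternative 2 | tert-butyl{[(1R)-2-ethenylcyclohex-2-en-1-yl]oxy}dimethylsilane | C=CC1=CCCC[C@H]1O[Si](C)(C)C(C)(C)C
A4 | alternative 2 | citraconic anhydride | CC1=CC(=O)OC1=O
A5 | alternative 2 | endo cycloadduct (tricyclic anhydride with C8 methyl, C5=C6 alkene and C4 silyloxy group) | O=C1OC(=O)[C@@H]2[C@@H]3CCC[C@@H](O[Si](C)(C)C(C)(C)C)C3=CC[C@]12C
A6 | alternative 3 | 6-diazo-4-hydroxy-3-methoxy-5-{[(1R,2R,4aS,8aS)-1,2,4a,5-tetramethyl-1,2,3,4,4a,7,8,8a-octahydronaphthalen-2-yl]methyl}cyclohexa-2,4-dien-1-one | COC1=CC(=O)C(=[N+]=[N-])C(C[C@@]2(C)CC[C@]3(C)C(C)=CCC[C@H]3[C@H]2C)=C1O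
A7 | alternative 3 | methyl 3-methoxy-4-oxo-5-{[(1R,2R,4aS,8aS)-1,2,4a,5-tetramethyl-1,2,3,4,4a,7,8,8a-octahydronaphthalen-2-yl]methyl}cyclopent-2-ene-1-carboxylate | COC(=O)[C@@H]1C=C(OC)C(=O)[C@H]1C[C@@]1(C)CC[C@]2(C)C(C)=CCC[C@H]2[C@H]1C
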